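**Plan**

1. Retrosynthesis: remove the C18 acetate and turn the exocyclic C8=C17 methylene of ring B into a C8 ketone (Wittig). Written as its silyl enol ether C8=C9, ring B is a cyclohexene, the retron of a [4+2] cycloaddition.
2. Cut C6–C7 and C5–C10 together: diene C7=C8(OSi)–C9=C10 and dienophile C5=C6, joined by C1–C4 (the future ring A). A phenylsulfonyl group on C6 activates the alkene and is expelled afterwards.
3. Cut C1–C10 (sp3–sp2 Suzuki–Miyaura): an enol triflate carrying the C9 side chain (from pentane-2,4-dione and a C11–C15 bromide) and a C4-quaternary allyl vinyl sulfone.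
4. Forward: two fragments, coupling, silyl dienol ether, one intramolecular Diels–Alder reaction that closes ring B and ring A, then loss of sulfinate, hydrogenation, saponification, methylenation, acetylation.
5. Stereochemistry: C13 from (R)-monomethyl 3-methylglutarate; C4 from catalytic desymmetrisation of a prochiral 1,3-diol; C5 and C10 from C4 in the chair-like transition state; C9 by equilibration next to the C8 ketone.

Key step: step 12

Remark: labdane numbering is used for the skeleton (C17 = exocyclic methylene carbon, C18 = 4α-CH2O, C19 = 4β-CH3, C20 = 10β-CH3; labdane names imply 5α-H, 9α-H, 10β-CH3); the target is read as (13S)-18-acetoxylabd-8(17)-en-15-oic acid.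

**Route**

Step 1
Reactants: 1 (3R)-5-methoxy-3-methyl-5-oxopentanoic acid [(R)-monomethyl 3-methylglutarate]
Product: 3 (4S)-4-methyloxan-2-one, via hydroxy acid 2 (not isolated)
Conditions: LiBH4, THF, 0 °C to rt; then 2 M HCl, rt
Reagents that add atoms: none
Why: Chemoselective borohydride reduction, in which LiBH4 reduces the methyl ester while the lithium carboxylate is inert and acidification closes the δ-lactone (lactonisation), the future C13 stereocentre being untouched.

Step 2
Reactants: 3 (4S)-4-methyloxan-2-one
Product: 5 methyl (3R)-5-bromo-3-methylpentanoate, via bromo acid 4 (not isolated)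
Conditions: HBr (33% in AcOH), 60 °C; then MeOH, rt
Reagents that add atoms: hydrogen bromide, Br; methanol, CO
Why: Acid-mediated SN2 opening of the lactone by bromide at the primary O–CH2 carbon followed by Fischer esterification of the acid, with no bond to the stereocentre affected.

Step 3
Reactants: 5 methyl (3R)-5-bromo-3-methylpentanoate, 6 pentane-2,4-dione
Product: 7 methyl (3S)-6-acetyl-3-methyl-7-oxooctanoate
Conditions: K2CO3, NaI (cat.), acetone, reflux
Reagents that add atoms: none
Why: C-Alkylation of the potassium enolate of a 1,3-diketone by a primary halide (SN2, assisted by Finkelstein exchange) is a standard way to 3-alkylpentane-2,4-diones.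

Step 4
Reactants: 7 methyl (3S)-6-acetyl-3-methyl-7-oxooctanoate
Product: 8 methyl (3S,6E)-6-acetyl-3-methyl-7-(trifluoromethylsulfonyloxy)oct-6-enoate
Conditions: Tf2O, Me4NOH (aq.), toluene–hexane, 5 °C
Reagents that add atoms: trifluoromethanesulfonic anhydride, O=S(=O)(OS(=O)(=O)C(F)(F)F)C(F)(F)F
Why: O-Sulfonylation (enol triflate formation) of the non-chelated tetramethylammonium enolate should place the triflate trans to the remaining acetyl group (E), the geometry that later puts the tether outside on the diene; the diketone is symmetrical, so no regiochemical question arises.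

Step 5
Reactants: 9 diethyl 2-methylpropanedioate, 10 3-bromoprop-1-ene
Product: 11 diethyl 2-methyl-2-(prop-2-en-1-yl)propanedioate
Conditions: NaH, THF, 0 °C to rt
Reagents that add atoms: none
Why: Malonic ester alkylation of the sodium enolate with an allylic bromide (SN2).

Step 6
Reactants: 11 diethyl 2-methyl-2-(prop-2-en-1-yl)propanedioate
Product: 12 2-methyl-2-(prop-2-en-1-yl)propane-1,3-diol
Conditions: LiAlH4, Et2O, 0 °C to reflux
Reagents that add atoms: none
Why: Exhaustive hydride reduction of both esters gives the prochiral 1,3-diol, with the isolated alkene untouched.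

Step 7
Reactants: 12 2-methyl-2-(prop-2-en-1-yl)propane-1,3-diol
Product: 13 [(2R)-2-(hydroxymethyl)-2-methylpent-4-en-1-yl] benzoate
Conditions: BzCl, Et3N, CuCl2 (cat.), chiral bis(oxazoline) ligand (cat., the enantiomer that gives the R monoester), THF, −40 °C
Reagents that add atoms: benzoyl chloride, O=C(Cl)c1ccccc1
Why: Catalytic enantioselective desymmetrising monobenzoylation of a prochiral 2,2-disubstituted propane-1,3-diol, in which the chiral copper bis(oxazoline) complex chelates the diol and activates one enantiotopic hydroxymethyl group, fixing the quaternary centre (future C4).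

Step 8
Reactants: 13 [(2R)-2-(hydroxymethyl)-2-methylpent-4-en-1-yl] benzoate
Product: 14 [(2S)-2-formyl-2-methylpent-4-en-1-yl] benzoate
Conditions: Dess–Martin periodinane, NaHCO3, CH2Cl2, 0 °C to rt
Reagents that add atoms: none
Why: Dess–Martin oxidation of the neopentyl alcohol, run directly and buffered so that 1,3-benzoyl migration cannot erode the enantiopurity, gives an aldehyde with no α-hydrogen that can neither epimerise nor eliminate benzoate.

Step 9
Reactants: 14 [(2S)-2-formyl-2-methylpent-4-en-1-yl] benzoate, 15 diethyl [(phenylsulfonyl)methyl]phosphonate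
Product: 16 [(2R,3E)-2-methyl-4-(phenylsulfonyl)-2-(prop-2-en-1-yl)but-3-en-1-yl] benzoate
Conditions: NaH, THF, 0 °C to rt
Reagents that add atoms: none
Why: Horner–Wadsworth–Emmons olefination with the sulfonyl-stabilised phosphonate anion should give the E vinyl sulfone (future C5=C6 with the activating group on C6) even with the hindered aldehyde.

Step 10
Reactants: 16 [(2R,3E)-2-methyl-4-(phenylsulfonyl)-2-(prop-2-en-1-yl)but-3-en-1-yl] benzoate, 8 methyl (3S,6E)-6-acetyl-3-methyl-7-(trifluoromethylsulfonyloxy)oct-6-enoate
Product: 18 methyl (3S,6E,11R,12E)-6-acetyl-11-(benzoyloxymethyl)-3,7,11-trimethyl-13-(phenylsulfonyl)trideca-6,12-dienoate, via alkylborane 17 (not isolated)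
Conditions: 9-BBN, THF, rt; then 8, Pd(dppf)Cl2 (cat.), AsPh3 (cat.), Cs2CO3, DMF–H2O, rt
Reagents that add atoms: none
Why: 9-BBN hydroborates only the unhindered terminal allyl alkene (anti-Markovnikov; the electron-poor neopentyl vinyl sulfone is left), and the B-alkyl Suzuki–Miyaura coupling then joins C1 to C10 with retention of the triflate geometry.

Step 11
Reactants: 18 methyl (3S,6E,11R,12E)-6-acetyl-11-(benzoyloxymethyl)-3,7,11-trimethyl-13-(phenylsulfonyl)trideca-6,12-dienoate
Product: 19 methyl (3S,6E,11R,12E)-11-(benzoyloxymethyl)-6-[1-(tert-butyldimethylsilyloxy)ethenyl]-3,7,11-trimethyl-13-(phenylsulfonyl)trideca-6,12-dienoate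
Conditions: TBSOTf, Et3N, CH2Cl2, 0 °C
Reagents that add atoms: tert-butyldimethylsilyl trifluoromethanesulfonate, CC(C)(C)[Si](C)(C)OS(=O)(=O)C(F)(F)F
Why: Soft enolisation (silyl triflate and amine) removes a proton from the unhindered acetyl methyl to give the cross-conjugated 2-silyloxy diene without touching the C9=C10 geometry, the esters or the sulfone.

Step 12
Reactants: 19 methyl (3S,6E,11R,12E)-11-(benzoyloxymethyl)-6-[1-(tert-butyldimethylsilyloxy)ethenyl]-3,7,11-trimethyl-13-(phenylsulfonyl)trideca-6,12-dienoate
Product: 20 methyl (13S)-18-benzoyloxy-8-(tert-butyldimethylsilyloxy)-6α-(phenylsulfonyl)-17-norlabd-8-en-15-oate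
Conditions: PhMe (0.01 M), BHT (cat.), 140 °C, sealed tube
Reagents that add atoms: none
Why: Concerted, asynchronous intramolecular [4+2] cycloaddition of the electron-rich 2-silyloxy diene C7=C8–C9=C10 (HOMO raised by the silyloxy and three alkyl groups) onto the sulfone-activated alkene C5=C6 (LUMO lowered by SO2Ph); the closest known reaction type is the thermal intramolecular Diels–Alder reaction of sulfonyl-substituted 1,7,9-decatrienes and of 2-silyloxy dienes. Ring B closes as the cyclohexene of the cycloaddition itself (bonds C6–C7 and C5–C10), and ring A closes in the fused (type 1) mode through the four-carbon tether C1–C4 in a chair-like arrangement, the tether dictating the regiochemistry against the weak electronic preference of the two partners. C5 and C10 are set trans (5α-H, 10β-CH3) because the E geometry of C9=C10 holds the tether outside and the quaternary C4 can only sit exo, away from the substituted C9/C10 half of the diene, which puts H-5 and the sulfone endo (6α-SO2Ph, a centre erased in step 13). Their sense relative to C4 follows from the chair-like tether, in which the small C19 methyl takes the axial site (close to C5=C6 and syn to C20) and the larger, rotationally more demanding CH2OBz takes the equatorial site anti to the forming C5–C10 bond, giving 4β-CH3 and 4α-CH2OBz. The step therefore needs regio-, trans-fusion and π-facial selectivity: the first is secured by the tether, the second by the diene geometry and the exo demand of C4, and the third only by the size difference at C4, which is the weakest control element. The silyl enol ether emerges as C8=C9, so C9 is left to be set under thermodynamic control after unmasking.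

Step 13
Reactants: 20 methyl (13S)-18-benzoyloxy-8-(tert-butyldimethylsilyloxy)-6α-(phenylsulfonyl)-17-norlabd-8-en-15-oate
Product: 22 methyl (13S)-18-benzoyloxy-8-oxo-17-norlabd-6-en-15-oate, via keto sulfone 21 (not isolated)
Conditions: TBAF, THF, 0 °C; then DBU, rt
Reagents that add atoms: none
Why: Fluoride cleaves the silyl enol ether to the C8 ketone, and the C6 sulfinate, now β to the carbonyl, leaves by E1cB elimination under DBU, which also equilibrates C9 to the equatorial side chain (9α-H).

Step 14
Reactants: 22 methyl (13S)-18-benzoyloxy-8-oxo-17-norlabd-6-en-15-oate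
Product: 23 methyl (13S)-18-benzoyloxy-8-oxo-17-norlabdan-15-oate
Conditions: H2 (1 atm), Pd/C, EtOAc, rt
Reagents that add atoms: none
Why: Heterogeneous catalytic hydrogenation saturates only the conjugated C6=C7 bond, leaving ketone, benzoate and methyl ester, and creates no stereocentre.

Step 15
Reactants: 23 methyl (13S)-18-benzoyloxy-8-oxo-17-norlabdan-15-oate
Product: 24 (13S)-18-hydroxy-8-oxo-17-norlabdan-15-oic acid
Conditions: LiOH, THF–MeOH–H2O, 50 °C; then 1 M HCl
Reagents that add atoms: lithium hydroxide, [Li+].[OH-]
Why: Saponification cleaves both the methyl ester and the benzoate, and the basic medium keeps C9 in its thermodynamically preferred configuration.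

Step 16
Reactants: 24 (13S)-18-hydroxy-8-oxo-17-norlabdan-15-oic acid
Product: 25 (13S)-18-hydroxylabd-8(17)-en-15-oic acid
Conditions: Ph3PCH3Br, KOtBu (5 equiv each), THF, 0 to 60 °C; then aq. citric acid
Reagents that add atoms: methyltriphenylphosphonium bromide, C[P+](c1ccccc1)(c1ccccc1)c1ccccc1.[Br-]
Why: Wittig methylenation with excess ylide (the carboxylate and alkoxide are inert spectators) converts the C8 ketone into the exocyclic C8=C17 methylene, a transformation well known for 8-oxo-17-norlabdanes.

Step 17
Reactants: 25 (13S)-18-hydroxylabd-8(17)-en-15-oic acid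
Product: 26 (13S)-18-acetoxylabd-8(17)-en-15-oic acid
Conditions: Ac2O, pyridine, DMAP (cat.), CH2Cl2, rt; then H2O
Reagents that add atoms: acetic anhydride, CC(=O)OC(C)=O
Why: Nucleophile-catalysed acetylation of the primary C18 alcohol, any mixed anhydride at C15 being hydrolysed on aqueous work-up.

**Compound list**

1 | (3R)-5-methoxy-3-methyl-5-oxopentanoic acid [(R)-monomethyl 3-methylglutarate] | COC(=O)C[C@H](C)CC(=O)O | starting material
2 | (3S)-5-hydroxy-3-methylpentanoic acid (formed in the flask) | OCC[C@H](C)CC(=O)O | intermediate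
3 | (4S)-4-methyloxan-2-one | C[C@H]1CCOC(=O)C1 | intermediate
4 | (3R)-5-bromo-3-methylpentanoic acid (formed in the flask) | BrCC[C@H](C)CC(=O)O | intermediate
5 | methyl (3R)-5-bromo-3-methylpentanoate | BrCC[C@H](C)CC(=O)OC | intermediate
6 | pentane-2,4-dione | CC(=O)CC(C)=O | starting material
7 | methyl (3S)-6-acetyl-3-methyl-7-oxooctanoate | CC(=O)C(C(C)=O)CC[C@H](C)CC(=O)OC | intermediate
8 | methyl (3S,6E)-6-acetyl-3-methyl-7-(trifluoromethylsulfonyloxy)oct-6-enoate | C/C(OS(=O)(=O)C(F)(F)F)=C(\C(C)=O)CC[C@H](C)CC(=O)OC | intermediate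
9 | diethyl 2-methylpropanedioate | CCOC(=O)C(C)C(=O)OCC | starting material
10 | 3-bromoprop-1-ene (allyl bromide) | C=CCBr | starting material
11 | diethyl 2-methyl-2-(prop-2-en-1-yl)propanedioate | CCOC(=O)C(C)(CC=C)C(=O)OCC | intermediate
12 | 2-methyl-2-(prop-2-en-1-yl)propane-1,3-diol | OCC(C)(CO)CC=C | intermediate
13 | [(2R)-2-(hydroxymethyl)-2-methylpent-4-en-1-yl] benzoate | OC[C@](C)(COC(=O)c1ccccc1)CC=C | intermediate
14 | [(2S)-2-formyl-2-methylpent-4-en-1-yl] benzoate | O=C[C@](C)(COC(=O)c1ccccc1)CC=C | intermediate
15 | diethyl [(phenylsulfonyl)methyl]phosphonate | CCOP(=O)(CS(=O)(=O)c1ccccc1)OCC | starting material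
16 | [(2R,3E)-2-methyl-4-(phenylsulfonyl)-2-(prop-2-en-1-yl)but-3-en-1-yl] benzoate | O=S(=O)(c1ccccc1)/C=C/[C@](C)(COC(=O)c1ccccc1)CC=C | intermediate
17 | 9-[(4R,5E)-4-(benzoyloxymethyl)-4-methyl-6-(phenylsulfonyl)hex-5-en-1-yl]-9-borabicyclo[3.3.1]nonane (formed in the flask) | C1CCC2CCCC1B2CCC[C@@](C)(COC(=O)c3ccccc3)/C=C/S(=O)(=O)c3ccccc3 | intermediate
18 | methyl (3S,6E,11R,12E)-6-acetyl-11-(benzoyloxymethyl)-3,7,11-trimethyl-13-(phenylsulfonyl)trideca-6,12-dienoate | CC(=O)/C(CC[C@H](C)CC(=O)OC)=C(\C)CCC[C@@](C)(COC(=O)c1ccccc1)/C=C/S(=O)(=O)c1ccccc1 | intermediate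
19 | methyl (3S,6E,11R,12E)-11-(benzoyloxymethyl)-6-[1-(tert-butyldimethylsilyloxy)ethenyl]-3,7,11-trimethyl-13-(phenylsulfonyl)trideca-6,12-dienoate | C=C(O[Si](C)(C)C(C)(C)C)/C(CC[C@H](C)CC(=O)OC)=C(\C)CCC[C@@](C)(COC(=O)c1ccccc1)/C=C/S(=O)(=O)c1ccccc1 | intermediate
20 | methyl (13S)-18-benzoyloxy-8-(tert-butyldimethylsilyloxy)-6α-(phenylsulfonyl)-17-norlabd-8-en-15-oate | CC(C)(C)[Si](C)(C)OC=1C[C@H](S(=O)(=O)c3ccccc3)[C@H]2[C@](C)(COC(=O)c3ccccc3)CCC[C@]2(C)C=1CC[C@H](C)CC(=O)OC | intermediate
21 | methyl (13S)-18-benzoyloxy-8-oxo-6α-(phenylsulfonyl)-17-norlabdan-15-oate (formed in the flask) | O=C1C[C@H](S(=O)(=O)c3ccccc3)[C@H]2[C@](C)(COC(=O)c3ccccc3)CCC[C@]2(C)[C@H]1CC[C@H](C)CC(=O)OC | intermediate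
22 | methyl (13S)-18-benzoyloxy-8-oxo-17-norlabd-6-en-15-oate | O=C1C=C[C@H]2[C@](C)(COC(=O)c3ccccc3)CCC[C@]2(C)[C@H]1CC[C@H](C)CC(=O)OC | intermediate
23 | methyl (13S)-18-benzoyloxy-8-oxo-17-norlabdan-15-oate | O=C1CC[C@H]2[C@](C)(COC(=O)c3ccccc3)CCC[C@]2(C)[C@H]1CC[C@H](C)CC(=O)OC | intermediate
24 | (13S)-18-hydroxy-8-oxo-17-norlabdan-15-oic acid | O=C1CC[C@H]2[C@](C)(CO)CCC[C@]2(C)[C@H]1CC[C@H](C)CC(=O)O | intermediate
25 | (13S)-18-hydroxylabd-8(17)-en-15-oic acid | C=C1CC[C@H]2[C@](C)(CO)CCC[C@]2(C)[C@H]1CC[C@H](C)CC(=O)O | intermediate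
26 | (13S)-18-acetoxylabd-8(17)-en-15-oic acid | C=C1CC[C@H]2[C@](C)(COC(C)=O)CCC[C@]2(C)[C@H]1CC[C@H](C)CC(=O)O | target

**Count and risks**

Total step count: 17. Longest linear sequence: 13 steps (steps 5 to 17, from diethyl 2-methylpropanedioate 9); steps 1 to 4 form the second branch, which joins in step 10.

Steps most likely to fail:

Step 12. The π-facial discrimination between the two chair-like transition states (methyl against benzoyloxymethyl at C4) may be too small at the temperature the cycloaddition needs, and a 1,5-hydrogen shift in the diene, which carries a Z methyl group, may compete. The fallback sets out from enone 18 and comes back at keto sulfone 21. Enone 18 is condensed with pyrrolidine and TiCl4 to the cross-conjugated pyrrolidine dienamine F1, a far more electron-rich diene than 19. F1 should undergo the same intramolecular cycloaddition at or below room temperature, where the two transition states are better differentiated and no sigmatropic shift competes, giving the enamine cycloadduct F2. Aqueous acetic acid hydrolyses F2 to 21, which is taken on with DBU as in step 13.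

Step 4. Geometric control may be lost in the O-sulfonylation (reaction through the chelated instead of the open enolate, or isomerisation during the coupling), so that the tether ends up cis to the acetyl group. The fallback sets out from diketone 7 and comes back at enone 18. Diketone 7 is triflated under chelation control (NaH, then Tf2O, Et2O, 0 °C), which should give the single (Z)-triflate F3. Coupling with borane 17 as in step 10 gives the (Z)-enone F4. F4 is equilibrated with 18 by visible light and a catalytic amount of iodine; 18 is separated by chromatography and F4 is recycled.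

Step 16. The basic ylide may enolise the hindered C8 ketone of the doubly anionic keto acid instead of adding to it, leaving the conversion incomplete. The fallback sets out from keto diester 23 and comes back at 25. Keto diester 23 is methylenated before saponification with the Takai–Lombardo reagent (Zn, CH2Br2, TiCl4, THF–CH2Cl2), a non-basic titanium methylene species that spares esters, to give the alkene diester F5. Saponification of F5 as in step 15 gives 25.

Further compounds
F1 | step 12 | methyl (3S,6E,11R,12E)-11-(benzoyloxymethyl)-3,7,11-trimethyl-13-(phenylsulfonyl)-6-[1-(pyrrolidin-1-yl)ethenyl]trideca-6,12-dienoate | C=C(N1CCCC1)/C(CC[C@H](C)CC(=O)OC)=C(\C)CCC[C@@](C)(COC(=O)c1ccccc1)/C=C/S(=O)(=O)c1ccccc1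
F2 | step 12 | methyl (13S)-18-benzoyloxy-6α-(phenylsulfonyl)-8-(pyrrolidin-1-yl)-17-norlabd-8-en-15-oate | C1CCCN1C=2C[C@H](S(=O)(=O)c3ccccc3)[C@H]4[C@](C)(COC(=O)c3ccccc3)CCC[C@]4(C)C=2CC[C@H](C)CC(=O)OC
F3 | step 4 | methyl (3S,6Z)-6-acetyl-3-methyl-7-(trifluoromethylsulfonyloxy)oct-6-enoate | C/C(OS(=O)(=O)C(F)(F)F)=C(/C(C)=O)CC[C@H](C)CC(=O)OC
F4 | step 4 | methyl (3S,6Z,11R,12E)-6-acetyl-11-(benzoyloxymethyl)-3,7,11-trimethyl-13-(phenylsulfonyl)trideca-6,12-dienoate | CC(=O)/C(CC[C@H](C)CC(=O)OC)=C(/C)CCC[C@@](C)(COC(=O)c1ccccc1)/C=C/S(=O)(=O)c1ccccc1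
F5 | step 16 | methyl (13S)-18-benzoyloxylabd-8(17)-en-15-oate | C=C1CC[C@H]2[C@](C)(COC(=O)c3ccccc3)CCC[C@]2(C)[C@H]1CC[C@H](C)CC(=O)OC
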